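Labdane numbering is used. Ring B is a cyclohexene whose C8=C9 double bond lies across the ring from the C5–C10 fusion bond. This is a [4+2] retron, so the first cut removes C5–C10 and C6–C7 and opens rings A and B together into a C7=C8–C9=C10 diene and a C5=C6 dienophile linked through C1–C4.
C6 carries a nitro group as activator and as the latent C6 oxygen. The 6β-acetate, the 7α-hydroxyl and the removal of a temporary 3β-oxygen follow the cycloaddition.
Open-chain cuts: C5=C6 (Henry condensation with nitromethane), C1–C10 (B-alkyl Suzuki coupling), C8–C7 and C8–C17 (methyl additions to an ester), C9–C11 (acetoacetate alkylation).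
Forward: the Z side-chain iodide is joined to ethyl acetoacetate and converted to the E-enol triflate, which is coupled with the pantolactone-derived C1–C5 piece. The isopropenyl diene and the nitroalkene are then installed, and one thermal step closes both rings.
Stereochemistry: 13Z comes with the commercial enynol. The C3 centre from (R)-pantolactone selects the diene face (C10). The alkene geometries and the nitro-endo transition state tie C5 and C6 to C10. The oxygens at C7 and C6 come from α-face attack on the rigid trans-decalin.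

Key step: step 17

Remark: the target SMILES is read as (5S,6S,7S,10S,13Z), that is 5α-H, 6β-OAc, 7α-OH and 10β-CH3. PMB = 4-methoxybenzyl, TBDPS = tert-butyldiphenylsilyl, TES = triethylsilyl.

Step 1
Reactants: 1 (Z)-3-methylpent-2-en-4-yn-1-ol
Product: 2 (Z)-tert-butyl[(3-methylpent-2-en-4-yn-1-yl)oxy]diphenylsilane
Conditions: TBDPSCl, imidazole, DMF, 0 °C to rt
Reagents that add atoms: tert-butylchlorodiphenylsilane, CC(C)(C)[Si](Cl)(c1ccccc1)c1ccccc1
Why: Imidazole-promoted silylation of a primary alcohol installs an ether that should survive base, organolithium, hydride, heat, DDQ and radical conditions until the final fluoride step, and it leaves the Z alkene untouched.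

Step 2
Reactants: 2 (Z)-enyne silyl ether
Product: 3 (Z)-tert-butyl[(3-methylpenta-2,4-dien-1-yl)oxy]diphenylsilane
Conditions: H2 (1 atm), Pd/CaCO3 poisoned with Pb(OAc)2, quinoline, hexane, rt
Reagents that add atoms: none
Why: Lindlar-type semihydrogenation of a terminal alkyne should stop at the vinyl group on the poisoned catalyst, and the trisubstituted Z alkene is not reduced or isomerised.

Step 3
Reactants: 3 (Z)-diene silyl ether
Product: 5 (Z)-5-[(tert-butyldiphenylsilyl)oxy]-3-methylpent-3-en-1-ol, via B-alkyl-9-BBN adduct 4 (not isolated)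
Conditions: 9-BBN, THF, 0 °C to rt; then NaOH, H2O2, 0 °C
Reagents that add atoms: hydrogen peroxide, OO
Why: In this hydroboration–oxidation the bulky borane should add anti-Markovnikov to the monosubstituted vinyl end of the diene much faster than to the trisubstituted alkene, giving the homoallylic alcohol with the Z geometry kept.

Step 4
Reactants: 5 (Z)-homoallylic alcohol
Product: 6 (Z)-tert-butyl[(5-iodo-3-methylpent-2-en-1-yl)oxy]diphenylsilane
Conditions: I2, PPh3, imidazole, CH2Cl2, 0 °C
Reagents that add atoms: iodine, II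
Why: Appel-type iodination converts the primary alcohol through its alkoxyphosphonium salt by SN2 displacement under neutral conditions that should not affect the silyl ether or the alkene.

Step 5
Reactants: 7 ethyl acetoacetate; 6 (Z)-side-chain iodide
Product: 9 ethyl (5Z)-2-acetyl-7-[(tert-butyldiphenylsilyl)oxy]-5-methylhept-5-enoate (racemic at C2), via sodium enolate 8 (not isolated)
Conditions: NaH, THF/DMF, 0 °C; then 6, 50 °C (7 in excess)
Reagents that add atoms: none
Why: The acetoacetic ester alkylation forms C9–C11, since the soft stabilised enolate should displace a primary iodide at carbon with little elimination, and the new stereocentre is erased in the next step.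

Step 6
Reactants: 9 2-alkylacetoacetate
Product: 10 ethyl (5Z)-7-[(tert-butyldiphenylsilyl)oxy]-5-methyl-2-[(1E)-1-(trifluoromethylsulfonyloxy)ethylidene]hept-5-enoate
Conditions: Tf2O, aq. Me4NOH, hexane/toluene, 0–5 °C
Reagents that add atoms: trifluoromethanesulfonic anhydride, O=S(=O)(OS(=O)(=O)C(F)(F)F)C(F)(F)F
Why: In this two-phase (Schotten–Baumann-type) enol triflation of a 2-substituted acetoacetate, the non-coordinating ammonium ion prevents chelation, so the enolate should adopt the dipole-minimised form with oxygen anti to the ester and give the E-triflate (CH3 cis to CO2Et).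

Step 7
Reactants: 11 (R)-pantolactone
Product: 12 (3R)-4,4-dimethyloxolane-2,3-diol (lactol, anomeric mixture)
Conditions: iBu2AlH (2.3 equiv), CH2Cl2, −78 °C; aq. potassium sodium tartrate
Reagents that add atoms: none
Why: Partial reduction of a lactone by iBu2AlH should stop at the lactol because the tetrahedral aluminium alkoxide is stable at low temperature, and the carbinol centre (future C3) is not involved.

Step 8
Reactants: 12 lactol
Product: 13 (3S)-2,2-dimethylpent-4-ene-1,3-diol
Conditions: Ph3PCH3Br, KOtBu (excess), THF, 0 °C to rt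
Reagents that add atoms: methyltriphenylphosphonium bromide, C[P+](c1ccccc1)(c1ccccc1)c1ccccc1.[Br-]
Why: Wittig methylenation of the open hydroxy-aldehyde form of a lactol is routine for sugar lactols, adds C1, and should not epimerise the adjacent alkoxide-bearing centre (the descriptor changes to S only through the priority rules).

Step 9
Reactants: 13 alkene diol
Product: 14 (2R,4S)-4-ethenyl-2-(4-methoxyphenyl)-5,5-dimethyl-1,3-dioxane
Conditions: 4-MeOC6H4CH(OMe)2, pyridinium p-toluenesulfonate (cat.), CH2Cl2, rt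
Reagents that add atoms: 4-methoxybenzaldehyde dimethyl acetal, COc1ccc(C(OC)OC)cc1
Why: Acid-catalysed transacetalisation of a 1,3-diol under thermodynamic control should give the chair dioxane with aryl and vinyl groups both equatorial, which fixes the acetal centre cis to C4.

Step 10
Reactants: 14 vinyl dioxane; 10 E-enol triflate
Product: 16 ethyl (2E,5Z)-7-[(tert-butyldiphenylsilyl)oxy]-2-{4-[(2R,4S)-2-(4-methoxyphenyl)-5,5-dimethyl-1,3-dioxan-4-yl]butan-2-ylidene}-5-methylhept-5-enoate, via B-alkyl-9-BBN adduct 15 (not isolated)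
Conditions: 14, 9-BBN, THF, rt; then 10, PdCl2(dppf) (5 mol %), Cs2CO3, DMF/H2O, rt to 50 °C
Reagents that add atoms: none
Why: The B-alkyl Suzuki–Miyaura coupling forms C1–C10, and since oxidative addition of the electron-poor triflate to zerovalent palladium and the reductive elimination both proceed with retention, the tether should end up trans to the ester.

Step 11
Reactants: 16 tetrasubstituted enoate
Product: 18 (3E,6Z)-8-[(tert-butyldiphenylsilyl)oxy]-3-{4-[(2R,4S)-2-(4-methoxyphenyl)-5,5-dimethyl-1,3-dioxan-4-yl]butan-2-ylidene}-2,6-dimethyloct-6-en-2-ol, via methyl ketone 17 (not isolated)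
Conditions: MeLi (4 equiv), Et2O, −78 to 0 °C
Reagents that add atoms: methyllithium, [Li]C
Why: Double 1,2-addition of a small organolithium to an ester brings in C7 and C17, and conjugate addition is blocked by the fully substituted β-carbon.

Step 12
Reactants: 18 tertiary allylic alcohol
Product: 20 tert-butyl{[(2Z,6E)-9-[(2R,4S)-2-(4-methoxyphenyl)-5,5-dimethyl-1,3-dioxan-4-yl]-3,7-dimethyl-6-(prop-1-en-2-yl)nona-2,6-dien-1-yl]oxy}diphenylsilane, via sulfamate ester salt 19 (not isolated)
Conditions: methyl N-(triethylammoniosulfonyl)carbamate, toluene, 50 °C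
Reagents that add atoms: none
Why: In this Burgess dehydration the only β-hydrogens of the sulfamate are on the two methyl groups, so the neutral syn elimination should give only the isopropenyl group and leave the C9=C10 geometry unchanged.

Step 13
Reactants: 20 diene acetal
Product: 21 (3S,6E,10Z)-12-[(tert-butyldiphenylsilyl)oxy]-3-[(4-methoxybenzyl)oxy]-2,2,6,10-tetramethyl-7-(prop-1-en-2-yl)dodeca-6,10-dien-1-ol
Conditions: iBu2AlH (3 equiv), CH2Cl2, −78 to 0 °C; aq. potassium sodium tartrate
Reagents that add atoms: none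
Why: In the reductive opening of a 4-methoxybenzylidene acetal, aluminium should bind the less hindered primary oxygen and hydride should go to the oxocarbenium ion, freeing the C5 alcohol and leaving the PMB ether on the C3 oxygen.

Step 14
Reactants: 21 primary alcohol
Product: 22 (3S,6E,10Z)-12-[(tert-butyldiphenylsilyl)oxy]-3-[(4-methoxybenzyl)oxy]-2,2,6,10-tetramethyl-7-(prop-1-en-2-yl)dodeca-6,10-dienal
Conditions: Dess–Martin periodinane, NaHCO3, CH2Cl2, 0 °C to rt
Reagents that add atoms: none
Why: The Dess–Martin oxidation works well on neopentyl alcohols, and the resulting aldehyde has no α-hydrogen, so it can neither enolise nor lose the β-alkoxy group.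

Step 15
Reactants: 22 aldehyde; 23 nitromethane
Product: 24 (4S,7E,11Z)-13-[(tert-butyldiphenylsilyl)oxy]-4-[(4-methoxybenzyl)oxy]-3,3,7,11-tetramethyl-1-nitro-8-(prop-1-en-2-yl)trideca-7,11-dien-2-ol (both C2 epimers)
Conditions: MeNO2 (excess), KOtBu (0.2 equiv), THF/t-BuOH, 0 °C to rt
Reagents that add atoms: none
Why: The Henry reaction forms C5–C6, excess nitromethane should drive the equilibrium for this pivalaldehyde-like substrate, and the uncontrolled carbinol centre disappears in the next step.

Step 16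
Reactants: 24 nitro alcohol
Product: 26 (1E,4S,7E,11Z)-13-[(tert-butyldiphenylsilyl)oxy]-4-[(4-methoxybenzyl)oxy]-3,3,7,11-tetramethyl-1-nitro-8-(prop-1-en-2-yl)trideca-1,7,11-triene (labdane atoms: C7H2=C8(CH3)–C9(side chain)=C10(CH3)–C1–C2–C3(OPMB)–C4(CH3)2–C5H=C6H–NO2), via nitro mesylate 25 (not isolated)
Conditions: MsCl, Et3N, CH2Cl2, −20 to 0 °C
Reagents that add atoms: none
Why: Mesylation followed by E1cB elimination of a β-nitro alcohol should give the more stable E nitroalkene, which cannot move out of conjugation because C4 is quaternary.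

Step 17
Reactants: 26 (E)-nitroalkene triene
Product: 27 (13Z)-3β-[(4-methoxybenzyl)oxy]-6α-nitro-15-[(tert-butyldiphenylsilyl)oxy]labda-8,13-diene (5α-H, 10β-CH3, trans-fused)
Conditions: toluene (0.01 M), 2,6-di-tert-butyl-4-methylphenol (0.2 equiv), sealed tube, 130 °C
Reagents that add atoms: none
Why: The nitro group lowers the LUMO of the C5=C6 dienophile, and a concerted, asynchronous, suprafacial [4+2] cycloaddition with the C7=C8–C9=C10 diene forms C5–C10 and C6–C7 in one event; the closest known reaction type is the thermal intramolecular Diels–Alder reaction of 1-nitro-1,7,9-decatrienes, which gives trans-fused nitro-octalins. Ring B closes as the six-membered cycloadduct ring, and ring A closes as the six-membered ring made of the C1–C4 tether and the new C5–C10 bond (fused mode, because a four-atom tether cannot reach the bridged orientation). C10 is set by the E geometry of C9=C10 (tether outside, methyl inside) together with the diene face attacked, and that face is chosen by the C3 centre, whose PMB ether should sit equatorial in the chair-like tether and so give the 3β-oxygen/10β-methyl relation. C5 follows from the nitro-endo, tether-exo transition state, which places H5 anti to the C10 methyl group (trans fusion), and C6 follows from the E nitroalkene, which keeps nitro trans to C4 and therefore 6α. The step needs sufficient rate, endo/exo selectivity and facial selectivity: strong nitro activation, the gem-dimethyl group next to the dienophile and high dilution with a radical inhibitor serve the first, the endo preference of nitro serves the second, and the C3 centre serves the third. Facial isomers are diastereomers and can be removed here, so the absolute configuration stays secure, and a cis-fused adduct with the correct C10 centre can still converge because C6 becomes a ketone next to C5.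

Step 18
Reactants: 27 6α-nitro decalin
Product: 29 (13Z)-3β-[(4-methoxybenzyl)oxy]-15-[(tert-butyldiphenylsilyl)oxy]labda-8,13-dien-6-one, via sodium nitronate 28 (not isolated)
Conditions: NaOMe, MeOH/THF, 0 °C to rt; then aq. TiCl3, NH4OAc (pH about 6), 0 °C to rt
Reagents that add atoms: water, O
Why: In the reductive form of the Nef reaction, trivalent titanium reduces the nitronate to the imine, buffered water hydrolyses it to the ketone, and the near-neutral medium should leave the ethers intact, keep C8=C9 out of conjugation and keep C5 in the more stable trans fusion.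

Step 19
Reactants: 29 β,γ-unsaturated 6-ketone
Product: 31 (13Z)-7α-hydroxy-3β-[(4-methoxybenzyl)oxy]-15-[(tert-butyldiphenylsilyl)oxy]labda-8,13-dien-6-one, via potassium dienolate 30 (not isolated)
Conditions: KN(SiMe3)2, THF, −78 °C; 2-(phenylsulfonyl)-3-phenyloxaziridine, −78 °C; AcOH quench at −78 °C
Reagents that add atoms: 2-(phenylsulfonyl)-3-phenyloxaziridine, O=S(=O)(c1ccccc1)N1OC1c1ccccc1
Why: In this enolate hydroxylation with an N-sulfonyloxaziridine (Davis oxidation), the doubly activated C7–H should be removed first, the dienolate should react at its α-carbon C7 rather than at the fully substituted C9, and oxygen should arrive pseudoaxially on the α face, away from the β-methyl groups on C10 and C4, giving 7α-OH.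

Step 20
Reactants: 31 7α-hydroxy ketone
Product: 32 (13Z)-3β-[(4-methoxybenzyl)oxy]-7α-(triethylsilyloxy)-15-[(tert-butyldiphenylsilyl)oxy]labda-8,13-dien-6-one
Conditions: Et3SiOTf, 2,6-lutidine, CH2Cl2, −78 to 0 °C
Reagents that add atoms: triethylsilyl trifluoromethanesulfonate, CC[Si](CC)(CC)OS(=O)(=O)C(F)(F)F
Why: Silylation with a silyl triflate and a hindered weak base should cap the allylic alcohol quickly and without enolisation, which blocks ketol shift and C7 epimerisation.

Step 21
Reactants: 32 7α-silyloxy ketone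
Product: 33 (13Z)-3β-[(4-methoxybenzyl)oxy]-7α-(triethylsilyloxy)-15-[(tert-butyldiphenylsilyl)oxy]labda-8,13-dien-6β-ol
Conditions: LiAlH4, Et2O, −20 to 0 °C
Reagents that add atoms: none
Why: In this hydride reduction under steric approach control, the β face of C6 is closed by the two syn-axial methyl groups on C4 and C10, so the small hydride should come from the α face and give the axial 6β-alcohol.

Step 22
Reactants: 33 6β-alcohol
Product: 34 (13Z)-6β-acetoxy-3β-[(4-methoxybenzyl)oxy]-7α-(triethylsilyloxy)-15-[(tert-butyldiphenylsilyl)oxy]labda-8,13-diene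
Conditions: Ac2O, DMAP, pyridine, 50 °C
Reagents that add atoms: acetic anhydride, CC(=O)OC(C)=O
Why: DMAP-catalysed acylation meets only one free hydroxyl group, and gentle heating should overcome the hindrance of the axial 6β position.

Step 23
Reactants: 34 PMB ether
Product: 35 (13Z)-6β-acetoxy-7α-(triethylsilyloxy)-15-[(tert-butyldiphenylsilyl)oxy]labda-8,13-dien-3β-ol
Conditions: DDQ, CH2Cl2/pH 7 phosphate buffer, 0 °C
Reagents that add atoms: none
Why: Oxidative PMB cleavage proceeds by hydride abstraction from the electron-rich benzylic position and hydrolysis of the oxocarbenium ion, which in buffered medium should spare the silyl ethers, the acetate and the alkenes.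

Step 24
Reactants: 35 3β-alcohol
Product: 36 (13Z)-6β-acetoxy-3β-[(imidazol-1-ylthiocarbonyl)oxy]-7α-(triethylsilyloxy)-15-[(tert-butyldiphenylsilyl)oxy]labda-8,13-diene
Conditions: 1,1'-thiocarbonyldiimidazole, DMAP (cat.), toluene, 90 °C
Reagents that add atoms: 1,1'-thiocarbonyldiimidazole, S=C(n1ccnc1)n1ccnc1
Why: Thioacylation of the equatorial 3β-alcohol under neutral conditions, as is common for 4,4-dimethyl-3β-ols, avoids the strong base of xanthate formation and so protects the acetate.

Step 25
Reactants: 36 thiocarbonylimidazolide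
Product: 37 (13Z)-6β-acetoxy-7α-(triethylsilyloxy)-15-[(tert-butyldiphenylsilyl)oxy]labda-8,13-diene
Conditions: Bu3SnH, AIBN (cat.), toluene, 100 °C
Reagents that add atoms: none
Why: In the Barton–McCombie deoxygenation the stannyl radical adds to sulfur, the C3–O bond fragments, and the secondary C3 radical in the rigid decalin has no alkene within reach, so it should simply abstract hydrogen and thereby remove the temporary stereocentre.

Step 26
Reactants: 37 bis-silyl ether
Product: 38 (13Z)-6β-acetoxylabda-8,13-diene-7α,15-diol, (5S,6S,7S,10S)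
Conditions: Bu4NF, AcOH (1:1), THF, 0 °C to rt
Reagents that add atoms: none
Why: Fluoride desilylation buffered with acetic acid should cleave both silyl ethers without acid ionisation of the C7 allylic alcohol, and the acetate cannot migrate because the trans-diaxial 6β and 7α oxygens cannot share a cyclic orthoester.

Compound list
1 | (Z)-3-methylpent-2-en-4-yn-1-ol | C#C/C(C)=C\CO | starting material
2 | (Z)-tert-butyl[(3-methylpent-2-en-4-yn-1-yl)oxy]diphenylsilane | C#C/C(C)=C\CO[Si](c1ccccc1)(c1ccccc1)C(C)(C)C | intermediate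
3 | (Z)-tert-butyl[(3-methylpenta-2,4-dien-1-yl)oxy]diphenylsilane | C=C/C(C)=C\CO[Si](c1ccccc1)(c1ccccc1)C(C)(C)C | intermediate
4 | B-[(Z)-5-(tert-butyldiphenylsilyloxy)-3-methylpent-3-en-1-yl]-9-borabicyclo[3.3.1]nonane | C(CB1C2CCCC1CCC2)/C(C)=C\CO[Si](c1ccccc1)(c1ccccc1)C(C)(C)C | intermediate
5 | (Z)-5-[(tert-butyldiphenylsilyl)oxy]-3-methylpent-3-en-1-ol | OCC/C(C)=C\CO[Si](c1ccccc1)(c1ccccc1)C(C)(C)C | intermediate
6 | (Z)-tert-butyl[(5-iodo-3-methylpent-2-en-1-yl)oxy]diphenylsilane | ICC/C(C)=C\CO[Si](c1ccccc1)(c1ccccc1)C(C)(C)C | intermediate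
7 | ethyl acetoacetate | CCOC(=O)CC(C)=O | starting material
8 | sodium enolate of ethyl acetoacetate | [Na+].CCOC(=O)C=C(C)[O-] | intermediate
9 | ethyl (5Z)-2-acetyl-7-[(tert-butyldiphenylsilyl)oxy]-5-methylhept-5-enoate (racemic at C2) | CCOC(=O)C(CC/C(C)=C\CO[Si](c1ccccc1)(c1ccccc1)C(C)(C)C)C(C)=O | intermediate
10 | ethyl (5Z)-7-[(tert-butyldiphenylsilyl)oxy]-5-methyl-2-[(1E)-1-(trifluoromethylsulfonyloxy)ethylidene]hept-5-enoate | CCOC(=O)/C(CC/C(C)=C\CO[Si](c1ccccc1)(c1ccccc1)C(C)(C)C)=C(\C)OS(=O)(=O)C(F)(F)F | intermediate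
11 | (R)-pantolactone | CC1(C)COC(=O)[C@@H]1O | starting material
12 | (3R)-4,4-dimethyloxolane-2,3-diol (anomeric mixture) | CC1(C)COC(O)[C@@H]1O | intermediate
13 | (3S)-2,2-dimethylpent-4-ene-1,3-diol | C=C[C@H](O)C(C)(C)CO | intermediate
14 | (2R,4S)-4-ethenyl-2-(4-methoxyphenyl)-5,5-dimethyl-1,3-dioxane | C=C[C@@H]1O[C@H](c2ccc(OC)cc2)OCC1(C)C | intermediate
15 | B-{2-[(2R,4S)-2-(4-methoxyphenyl)-5,5-dimethyl-1,3-dioxan-4-yl]ethyl}-9-borabicyclo[3.3.1]nonane | C(CB1C2CCCC1CCC2)[C@@H]1O[C@H](c2ccc(OC)cc2)OCC1(C)C | intermediate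
16 | ethyl (2E,5Z)-7-[(tert-butyldiphenylsilyl)oxy]-2-{4-[(2R,4S)-2-(4-methoxyphenyl)-5,5-dimethyl-1,3-dioxan-4-yl]butan-2-ylidene}-5-methylhept-5-enoate | CCOC(=O)/C(CC/C(C)=C\CO[Si](c1ccccc1)(c1ccccc1)C(C)(C)C)=C(\C)CC[C@@H]1O[C@H](c2ccc(OC)cc2)OCC1(C)C | intermediate
17 | (3E,6Z)-8-[(tert-butyldiphenylsilyl)oxy]-3-{4-[(2R,4S)-2-(4-methoxyphenyl)-5,5-dimethyl-1,3-dioxan-4-yl]butan-2-ylidene}-6-methyloct-6-en-2-one | CC(=O)/C(CC/C(C)=C\CO[Si](c1ccccc1)(c1ccccc1)C(C)(C)C)=C(\C)CC[C@@H]1O[C@H](c2ccc(OC)cc2)OCC1(C)C | intermediate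
18 | (3E,6Z)-8-[(tert-butyldiphenylsilyl)oxy]-3-{4-[(2R,4S)-2-(4-methoxyphenyl)-5,5-dimethyl-1,3-dioxan-4-yl]butan-2-ylidene}-2,6-dimethyloct-6-en-2-ol | CC(C)(O)/C(CC/C(C)=C\CO[Si](c1ccccc1)(c1ccccc1)C(C)(C)C)=C(\C)CC[C@@H]1O[C@H](c2ccc(OC)cc2)OCC1(C)C | intermediate
19 | triethylammonium salt of the N-(methoxycarbonyl)sulfamate ester of 18 | COC(=O)[N-]S(=O)(=O)OC(C)(C)/C(CC/C(C)=C\CO[Si](c1ccccc1)(c1ccccc1)C(C)(C)C)=C(\C)CC[C@@H]1O[C@H](c2ccc(OC)cc2)OCC1(C)C.CC[NH+](CC)CC | intermediate
20 | tert-butyl{[(2Z,6E)-9-[(2R,4S)-2-(4-methoxyphenyl)-5,5-dimethyl-1,3-dioxan-4-yl]-3,7-dimethyl-6-(prop-1-en-2-yl)nona-2,6-dien-1-yl]oxy}diphenylsilane | C=C(C)/C(CC/C(C)=C\CO[Si](c1ccccc1)(c1ccccc1)C(C)(C)C)=C(\C)CC[C@@H]1O[C@H](c2ccc(OC)cc2)OCC1(C)C | intermediate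
21 | (3S,6E,10Z)-12-[(tert-butyldiphenylsilyl)oxy]-3-[(4-methoxybenzyl)oxy]-2,2,6,10-tetramethyl-7-(prop-1-en-2-yl)dodeca-6,10-dien-1-ol | C=C(C)/C(CC/C(C)=C\CO[Si](c1ccccc1)(c1ccccc1)C(C)(C)C)=C(\C)CC[C@H](OCc1ccc(OC)cc1)C(C)(C)CO | intermediate
22 | (3S,6E,10Z)-12-[(tert-butyldiphenylsilyl)oxy]-3-[(4-methoxybenzyl)oxy]-2,2,6,10-tetramethyl-7-(prop-1-en-2-yl)dodeca-6,10-dienal | C=C(C)/C(CC/C(C)=C\CO[Si](c1ccccc1)(c1ccccc1)C(C)(C)C)=C(\C)CC[C@H](OCc1ccc(OC)cc1)C(C)(C)C=O | intermediate
23 | nitromethane | C[N+](=O)[O-] | starting material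
24 | (4S,7E,11Z)-13-[(tert-butyldiphenylsilyl)oxy]-4-[(4-methoxybenzyl)oxy]-3,3,7,11-tetramethyl-1-nitro-8-(prop-1-en-2-yl)trideca-7,11-dien-2-ol (C2 epimers) | C=C(C)/C(CC/C(C)=C\CO[Si](c1ccccc1)(c1ccccc1)C(C)(C)C)=C(\C)CC[C@H](OCc1ccc(OC)cc1)C(C)(C)C(O)C[N+](=O)[O-] | intermediate
25 | methanesulfonate of 24 | C=C(C)/C(CC/C(C)=C\CO[Si](c1ccccc1)(c1ccccc1)C(C)(C)C)=C(\C)CC[C@H](OCc1ccc(OC)cc1)C(C)(C)C(C[N+](=O)[O-])OS(C)(=O)=O | intermediate
26 | (1E,4S,7E,11Z)-13-[(tert-butyldiphenylsilyl)oxy]-4-[(4-methoxybenzyl)oxy]-3,3,7,11-tetramethyl-1-nitro-8-(prop-1-en-2-yl)trideca-1,7,11-triene | C=C(C)/C(CC/C(C)=C\CO[Si](c1ccccc1)(c1ccccc1)C(C)(C)C)=C(\C)CC[C@H](OCc1ccc(OC)cc1)C(C)(C)/C=C/[N+](=O)[O-] | intermediate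
27 | (13Z)-3β-[(4-methoxybenzyl)oxy]-6α-nitro-15-[(tert-butyldiphenylsilyl)oxy]labda-8,13-diene | [O-][N+](=O)[C@H]1CC(C)=C(CC/C(C)=C\CO[Si](c3ccccc3)(c3ccccc3)C(C)(C)C)[C@@]2(C)CC[C@H](OCc3ccc(OC)cc3)C(C)(C)[C@H]12 | intermediate
28 | sodium 6-nitronate of 27 | [Na+].[O-][N+]([O-])=C1CC(C)=C(CC/C(C)=C\CO[Si](c3ccccc3)(c3ccccc3)C(C)(C)C)[C@@]2(C)CC[C@H](OCc3ccc(OC)cc3)C(C)(C)[C@H]12 | intermediate
29 | (13Z)-3β-[(4-methoxybenzyl)oxy]-15-[(tert-butyldiphenylsilyl)oxy]labda-8,13-dien-6-one | O=C1CC(C)=C(CC/C(C)=C\CO[Si](c3ccccc3)(c3ccccc3)C(C)(C)C)[C@@]2(C)CC[C@H](OCc3ccc(OC)cc3)C(C)(C)[C@H]12 | intermediate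
30 | potassium 6,8-dien-6-olate of 29 | [K+].[O-]C1=CC(C)=C(CC/C(C)=C\CO[Si](c3ccccc3)(c3ccccc3)C(C)(C)C)[C@@]2(C)CC[C@H](OCc3ccc(OC)cc3)C(C)(C)[C@H]12 | intermediate
31 | (13Z)-7α-hydroxy-3β-[(4-methoxybenzyl)oxy]-15-[(tert-butyldiphenylsilyl)oxy]labda-8,13-dien-6-one | O=C1[C@@H](O)C(C)=C(CC/C(C)=C\CO[Si](c3ccccc3)(c3ccccc3)C(C)(C)C)[C@@]2(C)CC[C@H](OCc3ccc(OC)cc3)C(C)(C)[C@H]12 | intermediate
32 | (13Z)-3β-[(4-methoxybenzyl)oxy]-7α-(triethylsilyloxy)-15-[(tert-butyldiphenylsilyl)oxy]labda-8,13-dien-6-one | O=C1[C@@H](O[Si](CC)(CC)CC)C(C)=C(CC/C(C)=C\CO[Si](c3ccccc3)(c3ccccc3)C(C)(C)C)[C@@]2(C)CC[C@H](OCc3ccc(OC)cc3)C(C)(C)[C@H]12 | intermediate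
33 | (13Z)-3β-[(4-methoxybenzyl)oxy]-7α-(triethylsilyloxy)-15-[(tert-butyldiphenylsilyl)oxy]labda-8,13-dien-6β-ol | O[C@@H]1[C@@H](O[Si](CC)(CC)CC)C(C)=C(CC/C(C)=C\CO[Si](c3ccccc3)(c3ccccc3)C(C)(C)C)[C@@]2(C)CC[C@H](OCc3ccc(OC)cc3)C(C)(C)[C@H]12 | intermediate
34 | (13Z)-6β-acetoxy-3β-[(4-methoxybenzyl)oxy]-7α-(triethylsilyloxy)-15-[(tert-butyldiphenylsilyl)oxy]labda-8,13-diene | CC(=O)O[C@@H]1[C@@H](O[Si](CC)(CC)CC)C(C)=C(CC/C(C)=C\CO[Si](c3ccccc3)(c3ccccc3)C(C)(C)C)[C@@]2(C)CC[C@H](OCc3ccc(OC)cc3)C(C)(C)[C@H]12 | intermediate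
35 | (13Z)-6β-acetoxy-7α-(triethylsilyloxy)-15-[(tert-butyldiphenylsilyl)oxy]labda-8,13-dien-3β-ol | CC(=O)O[C@@H]1[C@@H](O[Si](CC)(CC)CC)C(C)=C(CC/C(C)=C\CO[Si](c3ccccc3)(c3ccccc3)C(C)(C)C)[C@@]2(C)CC[C@H](O)C(C)(C)[C@H]12 | intermediate
36 | (13Z)-6β-acetoxy-3β-[(imidazol-1-ylthiocarbonyl)oxy]-7α-(triethylsilyloxy)-15-[(tert-butyldiphenylsilyl)oxy]labda-8,13-diene | CC(=O)O[C@@H]1[C@@H](O[Si](CC)(CC)CC)C(C)=C(CC/C(C)=C\CO[Si](c3ccccc3)(c3ccccc3)C(C)(C)C)[C@@]2(C)CC[C@H](OC(=S)n3ccnc3)C(C)(C)[C@H]12 | intermediate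
37 | (13Z)-6β-acetoxy-7α-(triethylsilyloxy)-15-[(tert-butyldiphenylsilyl)oxy]labda-8,13-diene | CC(=O)O[C@@H]1[C@@H](O[Si](CC)(CC)CC)C(C)=C(CC/C(C)=C\CO[Si](c3ccccc3)(c3ccccc3)C(C)(C)C)[C@@]2(C)CCCC(C)(C)[C@H]12 | intermediate
38 | (13Z)-6β-acetoxylabda-8,13-diene-7α,15-diol, (5S,6S,7S,10S) | CC(=O)O[C@@H]1[C@@H](O)C(C)=C(CC/C(C)=C\CO)[C@@]2(C)CCCC(C)(C)[C@H]12 | target

Total step count: 26.
Longest linear sequence: 23 steps (from 1 through steps 1–6 and 10–26). The pantolactone branch (steps 7–9) joins at step 10.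

Steps most likely to fail

Step 17. The fully substituted C10 terminus twists the diene out of the s-cis arrangement. The cycloaddition may therefore be slower than thermal decay of the nitroalkene or a hydrogen shift within the diene, and the facial bias from C3 may be small at high temperature. The fallback sets out from 26 and returns at 27. It forms the same two bonds one after the other and does not need an s-cis diene. With methylaluminium bis(2,6-diphenylphenoxide) in CH2Cl2 at −78 °C the nitroalkene should act as a 4π heterodiene (C5=C6–N=O). It should add across the electron-rich tetrasubstituted C9=C10 alkene in an inverse-demand hetero-[4+2] reaction, with C5 bonding to C10 and oxygen to the allylic tertiary C9. This gives the ring-A-fused cyclic nitronate F1. Gentle warming in toluene should then trigger the known [3,3]-sigmatropic shift of vinyl-substituted nitronates: O–C9 breaks, C6–C7 forms from the face bearing the isopropenyl group, and 27 results.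

Step 18. Removal of the axial 6β-hydrogen, which sits between two syn-axial methyl groups, may be slow. During hydrolysis the C8=C9 double bond may also move into conjugation with the new carbonyl group. The fallback sets out from 27 and returns at 29. The nitro group is reduced directly, without prior nitronate formation, with SnCl2, PhSH and Et3N in MeCN to the 6-oxime F2. The oxime is then cleaved reductively with aq. TiCl3 buffered by NH4OAc, through the imine, to 29.

Step 19. The dienolate may be attacked at C9 or on the β face. In the basic medium the free α-ketol may also epimerise at C7 or shift its carbonyl group to C7, where it would be conjugated. The fallback sets out from 29 and returns at 31, using neutral oxidation of an isolated enol derivative. t-BuMe2SiOTf and Et3N in CH2Cl2 should give the linear 6-silyloxy-6,8-diene F3. Catalytic OsO4 with N-methylmorpholine N-oxide in acetone/water should then osmylate the electron-rich trisubstituted C6=C7 bond from the α face. This should be faster than attack on the tetrasubstituted C8=C9 bond or on the side-chain alkene next to the bulky silyl ether. Collapse of the silyl hemiketal gives 31.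

Further compounds
F1 | step 17 | cyclic nitronate (1,2-oxazine N-oxide) with C5–C10 and O–C9 bonds, trans-fused to ring A, 9β-isopropenyl, 9α side chain, 3β-OPMB | C=C(C)[C@@]1(CC/C(C)=C\CO[Si](c3ccccc3)(c3ccccc3)C(C)(C)C)O[N+]([O-])=C[C@H]2C(C)(C)[C@@H](OCc3ccc(OC)cc3)CC[C@]12C
F2 | step 18 | (13Z)-3β-[(4-methoxybenzyl)oxy]-15-[(tert-butyldiphenylsilyl)oxy]labda-8,13-dien-6-one oxime | ON=C1CC(C)=C(CC/C(C)=C\CO[Si](c3ccccc3)(c3ccccc3)C(C)(C)C)[C@@]2(C)CC[C@H](OCc3ccc(OC)cc3)C(C)(C)[C@H]12
F3 | step 19 | (13Z)-6-(tert-butyldimethylsilyloxy)-3β-[(4-methoxybenzyl)oxy]-15-[(tert-butyldiphenylsilyl)oxy]labda-6,8,13-triene | CC(C)(C)[Si](C)(C)OC1=CC(C)=C(CC/C(C)=C\CO[Si](c3ccccc3)(c3ccccc3)C(C)(C)C)[C@@]2(C)CC[C@H](OCc3ccc(OC)cc3)C(C)(C)[C@H]12
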